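**Retrosynthetic overview**
1. Feature: in ring B the oxygen-bearing C2' and the carbon-bearing C3' are neighbours, and C3' has the C4' oxygen on its other side. The C2'–O and C3'–C bonds are therefore cut together, back to DMF and a C2'≡C3' aryne polarised by the C4' alkoxy group.
2. The prenyl chain is cut at C1''–C2''. The formyl carbon that DMF places on C3' becomes the benzylic CH2 (CHO → CH2OH → CH2Br) and is joined to 2-methylprop-1-enylmagnesium bromide under CuI catalysis.
3. Ring C is cut at O1–C2 and C2–C3 (one carbon from DMF dimethyl acetal). It is also cut at C3–C4, a Horner–Wadsworth–Emmons union of the ring B aldehyde (its carbon becomes C3) with a ring A α-anilinophosphonate (its carbon becomes C4).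
4. The aryne precursor comes from 3,4-dihydroxy-5-methoxybenzaldehyde by 4-O-MOM protection, 3-O-carbamoylation, acetalisation, carbamate-directed silylation at C2 and exchange of carbamate for triflate.
5. Ring order: rings A and B are bought as arenes, the dioxolane is a temporary protecting ring, and the transient benzoxete of the key step opens again. Ring C is the only ring built and closes last (step 17).

Key step: step 7

Remark: the target has no stereocentre and no stereogenic double bond. Phosphonate 24 and benzoxete 11 are racemic, and 12, 25, 27 and 28 are drawn without double-bond geometry because that geometry is lost later.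

Step 1
Reactants: 1 3,4-dihydroxy-5-methoxybenzaldehyde
Product: 2 3-hydroxy-5-methoxy-4-(methoxymethoxy)benzaldehyde
Conditions: MOMCl (1.05 equiv), i-Pr2NEt (1.2 equiv), DMF, 0 °C
Reagents that add atoms: chloromethyl methyl ether (MOMCl), COCCl
Why: Chemoselective Williamson-type O-alkylation under acidity control: the C4 hydroxyl, para to the formyl group, is by far the more acidic phenol, so about one equivalent of amine base ionises it alone and the chloromethyl ether caps that oxygen while the C3 hydroxyl stays free.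

Step 2
Reactants: 2 3-hydroxy-5-methoxy-4-(methoxymethoxy)benzaldehyde
Product: 3 5-formyl-3-methoxy-2-(methoxymethoxy)phenyl N,N-diethylcarbamate
Conditions: Et2NCOCl, K2CO3, MeCN, 80 °C
Reagents that add atoms: N,N-diethylcarbamoyl chloride, CCN(CC)C(=O)Cl
Why: O-Carbamoylation (nucleophilic acyl substitution) of the only free phenol installs the strongest oxygen-based director for the later metalation, and the carbonate base leaves the aldehyde and the MOM ether untouched.

Step 3
Reactants: 3 5-formyl-3-methoxy-2-(methoxymethoxy)phenyl N,N-diethylcarbamate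
Product: 4 5-(1,3-dioxolan-2-yl)-3-methoxy-2-(methoxymethoxy)phenyl N,N-diethylcarbamate
Conditions: TMSOCH2CH2OTMS, TMSOTf (5 mol %), CH2Cl2, −78 → −20 °C; pyridine quench
Reagents that add atoms: 1,2-bis(trimethylsilyloxy)ethane, C[Si](C)(C)OCCO[Si](C)(C)C
Why: Noyori acetalisation, in which catalytic TMSOTf activates the aldehyde at low temperature and formation of hexamethyldisiloxane drives the exchange without protic acid or heat, so the aryl MOM ether, whose unstabilised formaldehyde-type oxocarbenium ion forms far more slowly than the benzylic one, should survive.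

Step 4
Reactants: 4 5-(1,3-dioxolan-2-yl)-3-methoxy-2-(methoxymethoxy)phenyl N,N-diethylcarbamate
Product: 6 3-(1,3-dioxolan-2-yl)-5-methoxy-6-(methoxymethoxy)-2-(trimethylsilyl)phenyl N,N-diethylcarbamate, via aryllithium 5 (not isolated)
Conditions: s-BuLi, TMEDA, THF, −78 °C; TMSCl, −78 °C → rt
Reagents that add atoms: sec-butyllithium (lithium of 5), CCC(C)[Li]; chlorotrimethylsilane, C[Si](C)(C)Cl
Why: Directed ortho-metalation: the carbamate has a single free ortho position, which also lies ortho to the dioxolane, so the two directors cooperate and override the C–H beside the methoxy group, and silylation at −78 °C comes before any anionic ortho-Fries shift.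

Step 5
Reactants: 6 3-(1,3-dioxolan-2-yl)-5-methoxy-6-(methoxymethoxy)-2-(trimethylsilyl)phenyl N,N-diethylcarbamate
Product: 7 3-(1,3-dioxolan-2-yl)-5-methoxy-6-(methoxymethoxy)-2-(trimethylsilyl)phenol
Conditions: LiAlH4, THF, 0 → 65 °C; aq. potassium sodium tartrate
Reagents that add atoms: none
Why: Hydride reduction of the aryl carbamate (acyl substitution that expels the phenoxide, then reduction of the formamide to the amine) takes place at the carbonyl carbon away from the crowded ring, and the aryl–silicon bond, the acetal and the MOM ether are inert to LiAlH4 and to the non-acidic work-up.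

Step 6
Reactants: 7 3-(1,3-dioxolan-2-yl)-5-methoxy-6-(methoxymethoxy)-2-(trimethylsilyl)phenol
Product: 8 3-(1,3-dioxolan-2-yl)-5-methoxy-6-(methoxymethoxy)-2-(trimethylsilyl)phenyl trifluoromethanesulfonate
Conditions: Tf2O, pyridine, CH2Cl2, 0 °C
Reagents that add atoms: trifluoromethanesulfonic anhydride, O=S(=O)(OS(=O)(=O)C(F)(F)F)C(F)(F)F
Why: O-Sulfonylation of the phenol under pyridine buffering gives the o-silylaryl triflate (Kobayashi-type aryne precursor) without exposing the two acetal groups to acid.

Step 7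
Reactants: 8 3-(1,3-dioxolan-2-yl)-5-methoxy-6-(methoxymethoxy)-2-(trimethylsilyl)phenyl trifluoromethanesulfonate; 9 N,N-dimethylformamide
Product: 13 3-(1,3-dioxolan-2-yl)-2-hydroxy-5-methoxy-6-(methoxymethoxy)benzaldehyde, via aryne 10 (not isolated), via benzoxete aminal 11 (not isolated), via aminomethylene quinone methide 12 (not isolated)
Conditions: CsF (3 equiv), dry DMF (solvent), slow addition of 8, 25 °C; then H2O, aq. NH4Cl work-up
Reagents that add atoms: N,N-dimethylformamide 9, CN(C)C=O; water, O
Why: Fluoride attacks silicon at C2' and triflate leaves from C3', which gives aryne 10 with its triple bond between C2' and C3'. The carbonyl oxygen of DMF adds to C2', and the aryl anion left at C3' closes on the iminium carbon (4-exo-trig, overall a stepwise formal [2+2] addition) to benzoxete 11, the only ring closed in this step and one that is not kept. Ring strain opens 11 to the aminomethylene o-quinone methide 12, a vinylogous amide that added water hydrolyses to salicylaldehyde 13 and dimethylamine, so that the C2'–O and C3'–C bonds are both made in one operation. The closest known reaction type is the insertion of arynes into the C=O bond of formamides to give salicylaldehydes, in which 3-alkoxyarynes take the oxygen nucleophile meta to the alkoxy group. The selectivity needed is regiochemical: the C4' OMOM group next to C3' withdraws σ-electron density and distorts the aryne so that C2' is the more linear, more electrophilic terminus and the charge builds up at C3' beside oxygen, and this bias should outweigh the shielding of C2' by the C1' dioxolane because the attacking atom is a small carbonyl oxygen present as solvent. No stereocentre is formed.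

Step 8
Reactants: 13 3-(1,3-dioxolan-2-yl)-2-hydroxy-5-methoxy-6-(methoxymethoxy)benzaldehyde
Product: 14 3-(1,3-dioxolan-2-yl)-5-methoxy-2,6-bis(methoxymethoxy)benzaldehyde
Conditions: NaH, MOMCl, DMF, 0 °C
Reagents that add atoms: chloromethyl methyl ether (MOMCl), COCCl
Why: Williamson-type O-alkylation of the sodium phenoxide, formed irreversibly to break the hydrogen bond to the formyl group, caps the C2' oxygen with the same acetal type as the C4' oxygen so that both fall together at the end.

Step 9
Reactants: 14 3-(1,3-dioxolan-2-yl)-5-methoxy-2,6-bis(methoxymethoxy)benzaldehyde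
Product: 15 [3-(1,3-dioxolan-2-yl)-5-methoxy-2,6-bis(methoxymethoxy)phenyl]methanol
Conditions: NaBH4, MeOH, 0 °C
Reagents that add atoms: none
Why: Borohydride 1,2-reduction of a non-enolisable aryl aldehyde, to which the dioxolane and the MOM ethers are inert.

Step 10
Reactants: 15 [3-(1,3-dioxolan-2-yl)-5-methoxy-2,6-bis(methoxymethoxy)phenyl]methanol
Product: 17 2-[3-(bromomethyl)-5-methoxy-2,4-bis(methoxymethoxy)phenyl]-1,3-dioxolane, via benzylic mesylate 16 (not isolated)
Conditions: Ms2O, i-Pr2NEt, LiBr, THF, −20 → 0 °C; cold aqueous work-up, used at once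
Reagents that add atoms: methanesulfonic anhydride (mesyl group of 16), CS(=O)(=O)OS(C)(=O)=O; lithium bromide, [Li+].[Br-]
Why: Sulfonylation followed by nucleophilic displacement with bromide turns the alcohol into the bromide under basic to neutral, chloride-free conditions with a non-nucleophilic amine, which spares the three acetal groups, and the reactive bromide is carried on without storage.

Step 11
Reactants: 17 2-[3-(bromomethyl)-5-methoxy-2,4-bis(methoxymethoxy)phenyl]-1,3-dioxolane; 18 2-methylprop-1-enylmagnesium bromide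
Product: 19 2-[5-methoxy-2,4-bis(methoxymethoxy)-3-(3-methylbut-2-en-1-yl)phenyl]-1,3-dioxolane
Conditions: 18 (1.5 equiv, THF solution), CuI (10 mol %), THF, −30 → 0 °C
Reagents that add atoms: 2-methylprop-1-enylmagnesium bromide 18, CC(C)=C[Mg]Br
Why: Copper-catalysed Kumada-type sp3–sp2 cross-coupling: the alkenylcopper species formed from CuI and the Grignard reagent displaces the activated benzylic bromide, and bond formation at the alkenyl carbon fixes the trisubstituted double bond of the prenyl group with no allylic transposition.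

Step 12
Reactants: 19 2-[5-methoxy-2,4-bis(methoxymethoxy)-3-(3-methylbut-2-en-1-yl)phenyl]-1,3-dioxolane
Product: 20 5-methoxy-2,4-bis(methoxymethoxy)-3-(3-methylbut-2-en-1-yl)benzaldehyde
Conditions: PPTS (20 mol %), THF–H2O (4:1), 40 °C
Reagents that add atoms: water, O
Why: Acid-catalysed acetal hydrolysis with kinetic selection: the benzylic dioxolane ionises to an oxocarbenium ion stabilised by the ortho and para alkoxy groups and so cleaves at pyridinium-level acidity, at which aryl MOM ethers and the prenyl alkene do not react.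

Step 13
Reactants: 21 2,4-dihydroxybenzaldehyde
Product: 22 2,4-bis(methoxymethoxy)benzaldehyde
Conditions: NaH (2.5 equiv), MOMCl (2.5 equiv), DMF, 0 °C → rt
Reagents that add atoms: chloromethyl methyl ether (MOMCl), COCCl
Why: Double Williamson-type O-alkylation of the bis-phenoxide, with NaH chosen because the C2 hydroxyl is hydrogen-bonded to the formyl group.

Step 14
Reactants: 22 2,4-bis(methoxymethoxy)benzaldehyde
Product: 24 rac-diphenyl {[2,4-bis(methoxymethoxy)phenyl](phenylamino)methyl}phosphonate, via N-phenyl imine 23 (not isolated)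
Conditions: PhNH2, (PhO)2P(O)H, i-PrOH, 25 °C
Reagents that add atoms: aniline, Nc1ccccc1; diphenyl phosphite, O=[PH](Oc1ccccc1)Oc1ccccc1
Why: Kabachnik–Fields three-component reaction: aniline condenses to imine 23 and the P–H bond of diphenyl phosphite adds across C=N, giving a racemic N,P-acetal that serves as a ring A acyl anion equivalent and whose stereocentre is erased in the next step.

Step 15
Reactants: 20 5-methoxy-2,4-bis(methoxymethoxy)-3-(3-methylbut-2-en-1-yl)benzaldehyde; 24 rac-diphenyl {[2,4-bis(methoxymethoxy)phenyl](phenylamino)methyl}phosphonate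
Product: 26 1-[2,4-bis(methoxymethoxy)phenyl]-2-[5-methoxy-2,4-bis(methoxymethoxy)-3-(3-methylbut-2-en-1-yl)phenyl]ethan-1-one, via N-phenyl enamine 25 (not isolated)
Conditions: NaH, THF, 0 → 25 °C; then 1 M aq. HCl, THF, 0 → 25 °C
Reagents that add atoms: water, O
Why: Horner–Wadsworth–Emmons olefination of 20 with deprotonated 24, helped by diphenyl phosphate as a good leaving group, forms the future C3–C4 bond as N-aryl enamine 25, and dilute aqueous acid hydrolyses this enamine/ketimine to the deoxybenzoin faster than it attacks aryl MOM ethers.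

Step 16
Reactants: 26 1-[2,4-bis(methoxymethoxy)phenyl]-2-[5-methoxy-2,4-bis(methoxymethoxy)-3-(3-methylbut-2-en-1-yl)phenyl]ethan-1-one
Product: 27 1-[2,4-bis(methoxymethoxy)phenyl]-3-(dimethylamino)-2-[5-methoxy-2,4-bis(methoxymethoxy)-3-(3-methylbut-2-en-1-yl)phenyl]prop-2-en-1-one
Conditions: Me2NCH(OMe)2, toluene, 100 °C
Reagents that add atoms: N,N-dimethylformamide dimethyl acetal, COC(OC)N(C)C
Why: Condensation of the doubly activated methylene with the amide acetal (enaminone formation), the usual one-carbon insertion of the deoxybenzoin route to isoflavones, supplies C2 under neutral conditions that leave MOM and prenyl groups alone.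

Step 17
Reactants: 27 1-[2,4-bis(methoxymethoxy)phenyl]-3-(dimethylamino)-2-[5-methoxy-2,4-bis(methoxymethoxy)-3-(3-methylbut-2-en-1-yl)phenyl]prop-2-en-1-one
Product: 30 piscisoflavone A (7,2',4'-trihydroxy-5'-methoxy-3'-prenylisoflavone), via hydroxyaryl enaminone 28 (not isolated), via tris-MOM isoflavone 29 (not isolated)
Conditions: 3 M aq. HCl, MeOH, 45 °C, stopped as soon as 29 is consumed
Reagents that add atoms: none
Why: Acid-catalysed MOM solvolysis frees first the ring A phenol ortho to the carbonyl, which closes ring C by 6-endo-trig conjugate addition to the protonated enaminone and loss of dimethylamine, after which the three remaining MOM groups are exchanged to methanol under acid mild and brief enough to keep the prenyl alkene from adding to its flanking phenols.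

**Compound list**
1 | 3,4-dihydroxy-5-methoxybenzaldehyde | COc1cc(C=O)cc(O)c1O | starting material
2 | 3-hydroxy-5-methoxy-4-(methoxymethoxy)benzaldehyde | COCOc1c(O)cc(C=O)cc1OC | intermediate
3 | 5-formyl-3-methoxy-2-(methoxymethoxy)phenyl N,N-diethylcarbamate | CCN(CC)C(=O)Oc1cc(C=O)cc(OC)c1OCOC | intermediate
4 | 5-(1,3-dioxolan-2-yl)-3-methoxy-2-(methoxymethoxy)phenyl N,N-diethylcarbamate | CCN(CC)C(=O)Oc1cc(C2OCCO2)cc(OC)c1OCOC | intermediate
5 | [2-(diethylcarbamoyloxy)-6-(1,3-dioxolan-2-yl)-4-methoxy-3-(methoxymethoxy)phenyl]lithium | [Li]c1c(OC(=O)N(CC)CC)c(OCOC)c(OC)cc1C1OCCO1 | intermediate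
6 | 3-(1,3-dioxolan-2-yl)-5-methoxy-6-(methoxymethoxy)-2-(trimethylsilyl)phenyl N,N-diethylcarbamate | CCN(CC)C(=O)Oc1c([Si](C)(C)C)c(C2OCCO2)cc(OC)c1OCOC | intermediate
7 | 3-(1,3-dioxolan-2-yl)-5-methoxy-6-(methoxymethoxy)-2-(trimethylsilyl)phenol | COc1cc(C2OCCO2)c([Si](C)(C)C)c(O)c1OCOC | intermediate
8 | 3-(1,3-dioxolan-2-yl)-5-methoxy-6-(methoxymethoxy)-2-(trimethylsilyl)phenyl trifluoromethanesulfonate | COc1cc(C2OCCO2)c([Si](C)(C)C)c(OS(=O)(=O)C(F)(F)F)c1OCOC | intermediate
9 | N,N-dimethylformamide | CN(C)C=O | starting material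
10 | 2-[5-methoxy-4-(methoxymethoxy)-2,3-didehydrophenyl]-1,3-dioxolane (C2'≡C3' aryne) | COC1=C(OCOC)C#CC(C2OCCO2)=C1 | intermediate
11 | rac-6-(1,3-dioxolan-2-yl)-4-methoxy-3-(methoxymethoxy)-N,N-dimethyl-2H-1-benzoxet-2-amine | COc1cc(C2OCCO2)c2OC(N(C)C)c2c1OCOC | intermediate
12 | 6-[(dimethylamino)methylidene]-2-(1,3-dioxolan-2-yl)-4-methoxy-5-(methoxymethoxy)cyclohexa-2,4-dien-1-one | COC1=C(OCOC)C(=CN(C)C)C(=O)C(C2OCCO2)=C1 | intermediate
13 | 3-(1,3-dioxolan-2-yl)-2-hydroxy-5-methoxy-6-(methoxymethoxy)benzaldehyde | COc1cc(C2OCCO2)c(O)c(C=O)c1OCOC | intermediate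
14 | 3-(1,3-dioxolan-2-yl)-5-methoxy-2,6-bis(methoxymethoxy)benzaldehyde | COc1cc(C2OCCO2)c(OCOC)c(C=O)c1OCOC | intermediate
15 | [3-(1,3-dioxolan-2-yl)-5-methoxy-2,6-bis(methoxymethoxy)phenyl]methanol | COc1cc(C2OCCO2)c(OCOC)c(CO)c1OCOC | intermediate
16 | [3-(1,3-dioxolan-2-yl)-5-methoxy-2,6-bis(methoxymethoxy)phenyl]methyl methanesulfonate | COc1cc(C2OCCO2)c(OCOC)c(COS(C)(=O)=O)c1OCOC | intermediate
17 | 2-[3-(bromomethyl)-5-methoxy-2,4-bis(methoxymethoxy)phenyl]-1,3-dioxolane | COc1cc(C2OCCO2)c(OCOC)c(CBr)c1OCOC | intermediate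
18 | 2-methylprop-1-enylmagnesium bromide | CC(C)=C[Mg]Br | starting material
19 | 2-[5-methoxy-2,4-bis(methoxymethoxy)-3-(3-methylbut-2-en-1-yl)phenyl]-1,3-dioxolane | COc1cc(C2OCCO2)c(OCOC)c(CC=C(C)C)c1OCOC | intermediate
20 | 5-methoxy-2,4-bis(methoxymethoxy)-3-(3-methylbut-2-en-1-yl)benzaldehyde | COc1cc(C=O)c(OCOC)c(CC=C(C)C)c1OCOC | intermediate
21 | 2,4-dihydroxybenzaldehyde | O=Cc1ccc(O)cc1O | starting material
22 | 2,4-bis(methoxymethoxy)benzaldehyde | COCOc1ccc(C=O)c(OCOC)c1 | intermediate
23 | (E)-1-[2,4-bis(methoxymethoxy)phenyl]-N-phenylmethanimine | COCOc1ccc(/C=N/c2ccccc2)c(OCOC)c1 | intermediate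
24 | rac-diphenyl {[2,4-bis(methoxymethoxy)phenyl](phenylamino)methyl}phosphonate | COCOc1ccc(C(Nc2ccccc2)P(=O)(Oc2ccccc2)Oc2ccccc2)c(OCOC)c1 | intermediate
25 | N-{1-[2,4-bis(methoxymethoxy)phenyl]-2-[5-methoxy-2,4-bis(methoxymethoxy)-3-(3-methylbut-2-en-1-yl)phenyl]ethenyl}aniline | COCOc1ccc(C(Nc2ccccc2)=Cc2cc(OC)c(OCOC)c(CC=C(C)C)c2OCOC)c(OCOC)c1 | intermediate
26 | 1-[2,4-bis(methoxymethoxy)phenyl]-2-[5-methoxy-2,4-bis(methoxymethoxy)-3-(3-methylbut-2-en-1-yl)phenyl]ethan-1-one | COCOc1ccc(C(=O)Cc2cc(OC)c(OCOC)c(CC=C(C)C)c2OCOC)c(OCOC)c1 | intermediate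
27 | 1-[2,4-bis(methoxymethoxy)phenyl]-3-(dimethylamino)-2-[5-methoxy-2,4-bis(methoxymethoxy)-3-(3-methylbut-2-en-1-yl)phenyl]prop-2-en-1-one | COCOc1ccc(C(=O)C(=CN(C)C)c2cc(OC)c(OCOC)c(CC=C(C)C)c2OCOC)c(OCOC)c1 | intermediate
28 | 3-(dimethylamino)-1-[2-hydroxy-4-(methoxymethoxy)phenyl]-2-[5-methoxy-2,4-bis(methoxymethoxy)-3-(3-methylbut-2-en-1-yl)phenyl]prop-2-en-1-one | COCOc1ccc(C(=O)C(=CN(C)C)c2cc(OC)c(OCOC)c(CC=C(C)C)c2OCOC)c(O)c1 | intermediate
29 | 7-(methoxymethoxy)-3-[5-methoxy-2,4-bis(methoxymethoxy)-3-(3-methylbut-2-en-1-yl)phenyl]-4H-chromen-4-one | COCOc1ccc2c(c1)occ(-c1cc(OC)c(OCOC)c(CC=C(C)C)c1OCOC)c2=O | intermediate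
30 | piscisoflavone A, 3-[2,4-dihydroxy-5-methoxy-3-(3-methylbut-2-en-1-yl)phenyl]-7-hydroxy-4H-chromen-4-one | COc1cc(-c2coc3cc(O)ccc3c2=O)c(O)c(CC=C(C)C)c1O | target

**Totals**
Total step count: 17. Longest linear sequence: 15 (steps 1–12 and 15–17). Steps 13 and 14 form the ring A branch.

**Steps most likely to fail**

Step 7.
- Regiocontrol may erode if the dioxolane shields C2' enough for the DMF oxygen to add at C3'.
- The aryne may also be intercepted by the neighbouring MOM oxygen, or by the phenoxide that builds up.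
- Protodesilylation by traces of water may consume 8 before elimination.

The fallback gives up the aryne. It sets out from 4 and comes back at 19, so steps 5–11 are bypassed.
- Aryllithium 5 is made as in step 4 and quenched with B(OMe)3 to the dimethyl arylboronate F1.
- H2O2/NaOH oxidises it to the C2' phenol F2, and NaH/MOMCl gives the bis-MOM carbamate F3.
- LiAlH4 frees the C3' phenol F4, and Tf2O/pyridine gives the aryl triflate F5.
- Stille coupling with tributyl(3-methylbut-2-en-1-yl)stannane under the zerovalent palladium catalyst Pd(PPh3)4 (LiCl, DMF, 90 °C) places the prenyl group on C3' and gives 19.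

Step 10 (together with its use in step 11).
- The benzylic bromide carries two ortho alkoxy groups and may ionise on handling.
- A MOM oxygen may participate, closing a benzodioxine ring with loss of the methyl group.
- Self-alkylation may occur, and so may homocoupling during the copper step.

The fallback avoids any benzylic halide. It sets out from 13 and comes back at 19.
- Boc2O (i-Pr2NEt, cat. DMAP, CH2Cl2) gives the aryl tert-butyl carbonate F6.
- BH3·THF at 0 °C reduces the formyl group, without forming a free alkoxide, to the O-Boc salicyl alcohol F7.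
- At least two equivalents of 18 (THF, −78 °C → rt) first deprotonate the alcohol. The alkoxide takes over the Boc group and expels tert-butyl carbonate to give the o-quinone methide F8.
- A further equivalent of 18 then adds 1,4 to the exocyclic methylene to give the C3'-prenyl phenol F9.
- NaH/MOMCl converts this into 19.

Step 15.
- The carbanion of 24 is destabilised by the electron-rich ring A and may fragment back to imine 23 and phosphite.
- Addition to the electron-rich aldehyde 20 may be slow.
- The acid hydrolysis may strip part of the MOM groups.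

The fallback sets out from 20 (with 22 as partner) and comes back at 26.
- TsNHNH2 in MeOH gives the tosylhydrazone F10.
- NaOEt in EtOH at 70 °C (Bamford–Stevens conditions), in the presence of 22, releases the aryldiazomethane F11.
- This adds to the formyl group of 22, and loss of N2 with a 1,2-hydride shift (Büchner–Curtius–Schlotterbeck homologation) gives deoxybenzoin 26.

**Further compounds**
F1 | step 7 | dimethyl [2-(diethylcarbamoyloxy)-6-(1,3-dioxolan-2-yl)-4-methoxy-3-(methoxymethoxy)phenyl]boronate | COB(OC)c1c(C2OCCO2)cc(OC)c(OCOC)c1OC(=O)N(CC)CC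
F2 | step 7 | 3-(1,3-dioxolan-2-yl)-2-hydroxy-5-methoxy-6-(methoxymethoxy)phenyl N,N-diethylcarbamate | CCN(CC)C(=O)Oc1c(O)c(C2OCCO2)cc(OC)c1OCOC
F3 | step 7 | 3-(1,3-dioxolan-2-yl)-5-methoxy-2,6-bis(methoxymethoxy)phenyl N,N-diethylcarbamate | CCN(CC)C(=O)Oc1c(OCOC)c(C2OCCO2)cc(OC)c1OCOC
F4 | step 7 | 3-(1,3-dioxolan-2-yl)-5-methoxy-2,6-bis(methoxymethoxy)phenol | Oc1c(OCOC)c(C2OCCO2)cc(OC)c1OCOC
F5 | step 7 | 3-(1,3-dioxolan-2-yl)-5-methoxy-2,6-bis(methoxymethoxy)phenyl trifluoromethanesulfonate | COCOc1c(C2OCCO2)cc(OC)c(OCOC)c1OS(=O)(=O)C(F)(F)F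
F6 | step 10 | tert-butyl 2-(1,3-dioxolan-2-yl)-6-formyl-4-methoxy-5-(methoxymethoxy)phenyl carbonate | COc1cc(C2OCCO2)c(OC(=O)OC(C)(C)C)c(C=O)c1OCOC
F7 | step 10 | tert-butyl 2-(1,3-dioxolan-2-yl)-6-(hydroxymethyl)-4-methoxy-5-(methoxymethoxy)phenyl carbonate | COc1cc(C2OCCO2)c(OC(=O)OC(C)(C)C)c(CO)c1OCOC
F8 | step 10 | 2-(1,3-dioxolan-2-yl)-4-methoxy-5-(methoxymethoxy)-6-methylidenecyclohexa-2,4-dien-1-one | COC1=C(OCOC)C(=C)C(=O)C(C2OCCO2)=C1
F9 | step 10 | 2-(1,3-dioxolan-2-yl)-4-methoxy-5-(methoxymethoxy)-6-(3-methylbut-2-en-1-yl)phenol | COc1cc(C2OCCO2)c(O)c(CC=C(C)C)c1OCOC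
F10 | step 15 | N'-{[5-methoxy-2,4-bis(methoxymethoxy)-3-(3-methylbut-2-en-1-yl)phenyl]methylidene}-4-methylbenzenesulfonohydrazide | COc1cc(C=NNS(=O)(=O)c2ccc(C)cc2)c(OCOC)c(CC=C(C)C)c1OCOC
F11 | step 15 | 1-(diazomethyl)-5-methoxy-2,4-bis(methoxymethoxy)-3-(3-methylbut-2-en-1-yl)benzene | COc1cc(C=[N+]=[N-])c(OCOC)c(CC=C(C)C)c1OCOC
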